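**Strategy.** Ring C is disconnected across O1–C2 and C3–C4. The O1–C8a–C4a–C4 unit of ring A is treated as an o-quinone methide (an oxa-diene that already carries the C4 oxygen). C2–C3 is an (E)-alkene carrying the ring B aryl on C2 and an acetoxy group on C3. A chiral Brønsted acid generates the 4-methoxy-o-quinone methide from a prenylated salicylaldehyde and trimethyl orthoformate and joins it to the enol acetate in one inverse-demand oxa-[4+2] step. This closes ring C with every oxygen in place, so no oxidation is needed in the presence of the prenyl group. Deacylation and equilibrating solvolysis at C4 finish the synthesis.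

Key step: step 8

Remark: the facial sense of induction of the chiral acid in step 8 has to be found by experiment; the enantiomer of the catalyst that gives the drawn configuration is used.

Step 1
Reactants: 1 5-methoxybenzene-1,3-diol (5-methoxyresorcinol)
Product: 2 1-methoxy-3,5-bis(methoxymethoxy)benzene
Conditions: NaH (2.4 equiv), MOMCl (2.4 equiv), DMF, 0 °C to rt
Reagents that add atoms: chloromethyl methyl ether, COCCl
Why: Williamson-type O-alkylation of both phenoxides installs two MOM ethers that later direct both metalations.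

Step 2
Reactants: 2 1-methoxy-3,5-bis(methoxymethoxy)benzene
Product: 4 5-methoxy-1,3-bis(methoxymethoxy)-2-(3-methylbut-2-en-1-yl)benzene, via aryllithium 3 (not isolated)
Conditions: n-BuLi (1.1 equiv), THF, 0 °C; CuI (10 mol%), prenyl bromide (1.2 equiv), −78 °C to rt
Reagents that add atoms: 1-bromo-3-methylbut-2-ene (prenyl bromide), CC(C)=CCBr
Why: Directed ortho-metalation should occur at the carbon flanked by both chelating MOM ethers, and copper-catalysed SN2 allylation of the aryllithium places the prenyl group between the two future O1 and O7 oxygens.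

Step 3
Reactants: 4 5-methoxy-1,3-bis(methoxymethoxy)-2-(3-methylbut-2-en-1-yl)benzene
Product: 6 6-methoxy-2,4-bis(methoxymethoxy)-3-(3-methylbut-2-en-1-yl)benzaldehyde, via aryllithium 5 (not isolated)
Conditions: n-BuLi (1.2 equiv), TMEDA (1.2 equiv), THF, −20 to 0 °C; DMF (3 equiv); H2O
Reagents that add atoms: N,N-dimethylformamide, CN(C)C=O
Why: A second directed ortho-metalation can only take the two remaining ring positions, which are equivalent by symmetry and each flanked by OMe and OMOM, and formylation of the aryllithium with DMF gives the aldehyde with unambiguous regiochemistry.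

Step 4
Reactants: 6 6-methoxy-2,4-bis(methoxymethoxy)-3-(3-methylbut-2-en-1-yl)benzaldehyde
Product: 7 2,4-dihydroxy-6-methoxy-3-(3-methylbut-2-en-1-yl)benzaldehyde
Conditions: HCl (cat.), MeOH, rt; aqueous work-up
Reagents that add atoms: none
Why: Acid-catalysed acetal exchange (methanolysis of the MOM ethers) frees both phenols, and the prenyl group and the aldehyde (any dimethyl acetal reverts on aqueous work-up) should tolerate the short exposure at room temperature.

Step 5
Reactants: 7 2,4-dihydroxy-6-methoxy-3-(3-methylbut-2-en-1-yl)benzaldehyde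
Product: 8 4-formyl-3-hydroxy-5-methoxy-2-(3-methylbut-2-en-1-yl)phenyl acetate
Conditions: Ac2O (1.05 equiv), pyridine, CH2Cl2, 0 °C
Reagents that add atoms: acetic anhydride, CC(=O)OC(C)=O
Why: Chemoselective O-acylation is expected because the 2-OH is tied up in the hydrogen bond to the formyl group and doubly flanked, so only the more acidic, accessible 4-OH reacts with one equivalent of anhydride.

Step 6
Reactants: 9 4-[(tert-butyldimethylsilyl)oxy]benzaldehyde
Product: 10 (E)-tert-butyldimethyl{4-[2-(4,4,5,5-tetramethyl-1,3,2-dioxaborolan-2-yl)ethenyl]phenoxy}silane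
Conditions: CH2(Bpin)2 (1.2 equiv), lithium 2,2,6,6-tetramethylpiperidide (1.2 equiv), THF, −78 °C to rt
Reagents that add atoms: bis(4,4,5,5-tetramethyl-1,3,2-dioxaborolan-2-yl)methane, CC1(C)OB(CB2OC(C)(C)C(C)(C)O2)OC1(C)C
Why: Boron–Wittig olefination: the lithiated gem-diboronate adds to the aldehyde and syn-elimination of the boron oxide from the preferred adduct should give the (E)-alkenyl boronate, which supplies C3.

Step 7
Reactants: 10 (E)-tert-butyldimethyl{4-[2-(4,4,5,5-tetramethyl-1,3,2-dioxaborolan-2-yl)ethenyl]phenoxy}silane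
Product: 11 (E)-2-{4-[(tert-butyldimethylsilyl)oxy]phenyl}ethenyl acetate
Conditions: Cu(OAc)2 (2.2 equiv), Et3N (2 equiv), 4 Å MS, MeCN, rt, argon
Reagents that add atoms: copper diacetate, CC(=O)[O-].CC(=O)[O-].[Cu+2]
Why: Chan–Lam-type C–O coupling (alkenylboron to enol ester): transmetalation to divalent copper and reductive elimination with an acetate ligand should replace boron by acetoxy with retention of the (E)-geometry.

Step 8
Reactants: 8 4-formyl-3-hydroxy-5-methoxy-2-(3-methylbut-2-en-1-yl)phenyl acetate and 11 (E)-2-{4-[(tert-butyldimethylsilyl)oxy]phenyl}ethenyl acetate (2 equiv)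
Product: 14 (2R,3S,4S)-2-{4-[(tert-butyldimethylsilyl)oxy]phenyl}-4,5-dimethoxy-8-(3-methylbut-2-en-1-yl)-3,4-dihydro-2H-chromene-3,7-diyl diacetate, via dimethyl acetal 12 (not isolated), via methoxy-o-quinone methide 13 (not isolated)
Conditions: HC(OMe)3 (1.5 equiv), 3,3'-bis(2,4,6-triisopropylphenyl)-1,1'-binaphthyl-2,2'-diyl N-triflylphosphoramide (5 mol%, whichever enantiomer leads to the 2R,3S series), CH2Cl2, −20 °C to rt
Reagents that add atoms: trimethyl orthoformate, COC(OC)OC
Why: Proposed new method: acid-promoted acetalisation of 8 and loss of methanol give the hydrogen-bonded ion pair of o-quinone methide 13 with the chiral phosphoramide anion, which should undergo an asynchronous inverse-electron-demand oxa-[4+2] cycloaddition with 11, the C3–C4 bond leading and O1 closing onto the developing C2 benzylic cation. The closest known reaction types are the acid-catalysed three-component chroman synthesis from salicylaldehydes, orthoformates and styrenes and the chiral-phosphoramide-catalysed [4+2] cycloaddition of o-quinone methides with styrenes; new are the β-acyloxystyrene as the two-carbon partner and asymmetric control with a 4-alkoxy heterodiene. Ring C is closed in this [4+2] mode (in the stepwise limit a Prins addition followed by six-membered closure of the phenol oxygen onto the cation). C3 is set by the catalyst, whose anion is held by the phenol O–H and shields one face of the heterodiene during the irreversible C–C bond formation; C2 follows from the (E)-geometry of 11 (aryl and acetoxy trans, both equatorial); the 4-OMe is expected quasi-axial and cis to the 3-acetoxy group to avoid peri strain with 5-OMe, can equilibrate by ionisation, and is re-set in step 10 in any case. The step needs regioselectivity (C3, not C2, must bond to C4), which the p-silyloxyphenyl donor should secure because it stabilises positive charge at C2 far better than the ester-deactivated acetoxy oxygen could at C3, and chemoselectivity over the prenyl alkene, which the excess of the styrenyl partner and the 7-O-acetyl group (less nucleophilic ring A, more electrophilic heterodiene) should secure.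

Step 9
Reactants: 14 (2R,3S,4S)-2-{4-[(tert-butyldimethylsilyl)oxy]phenyl}-4,5-dimethoxy-8-(3-methylbut-2-en-1-yl)-3,4-dihydro-2H-chromene-3,7-diyl diacetate
Product: 15 (2R,3S,4S)-2-(4-hydroxyphenyl)-4,5-dimethoxy-8-(3-methylbut-2-en-1-yl)-3,4-dihydro-2H-chromene-3,7-diol
Conditions: K2CO3 (3 equiv), MeOH, 0 °C to rt, argon; aq. NH4Cl
Reagents that add atoms: none
Why: Base-mediated methanolysis (transesterification) should remove both acetates and cleave the aryl silyl ether, while C2, C3 and the C4 methyl ether are not touched, so no stereocentre changes.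

Step 10
Reactants: 15 (2R,3S,4S)-2-(4-hydroxyphenyl)-4,5-dimethoxy-8-(3-methylbut-2-en-1-yl)-3,4-dihydro-2H-chromene-3,7-diol
Product: 16 (2R,3S,4S)-2-(4-hydroxyphenyl)-5-methoxy-8-(3-methylbut-2-en-1-yl)-3,4-dihydro-2H-chromene-3,4,7-triol (5-O-methyl-8-prenylafzelechin-4β-ol)
Conditions: AcOH (1% v/v), acetone/H2O (1:1), high dilution, 40 °C, argon
Reagents that add atoms: water, O
Why: Acid-catalysed SN1 solvolysis (the reaction type known for 4-oxygenated flavans and for the epimerisation of leucoanthocyanidins): the C4 benzylic cation, stabilised by 5-OMe, 7-OH and O1, forms reversibly and is captured by the large excess of water, and the equilibrium should settle on the 4β epimer, whose quasi-axial 4-OH avoids peri strain with 5-OMe and is cis to the equatorial 3-OH, while C2 and C3 are not involved.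

**Compound list**

1 | 5-methoxybenzene-1,3-diol | COc1cc(O)cc(O)c1 | starting material
2 | 1-methoxy-3,5-bis(methoxymethoxy)benzene | COc1cc(OCOC)cc(OCOC)c1 | intermediate
3 | [4-methoxy-2,6-bis(methoxymethoxy)phenyl]lithium | [Li]c1c(OCOC)cc(OC)cc1OCOC | intermediate
4 | 5-methoxy-1,3-bis(methoxymethoxy)-2-(3-methylbut-2-en-1-yl)benzene | COc1cc(OCOC)c(CC=C(C)C)c(OCOC)c1 | intermediate
5 | [6-methoxy-2,4-bis(methoxymethoxy)-3-(3-methylbut-2-en-1-yl)phenyl]lithium | COc1cc(OCOC)c(CC=C(C)C)c(OCOC)c1[Li] | intermediate
6 | 6-methoxy-2,4-bis(methoxymethoxy)-3-(3-methylbut-2-en-1-yl)benzaldehyde | COc1cc(OCOC)c(CC=C(C)C)c(OCOC)c1C=O | intermediate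
7 | 2,4-dihydroxy-6-methoxy-3-(3-methylbut-2-en-1-yl)benzaldehyde | COc1cc(O)c(CC=C(C)C)c(O)c1C=O | intermediate
8 | 4-formyl-3-hydroxy-5-methoxy-2-(3-methylbut-2-en-1-yl)phenyl acetate | COc1cc(OC(C)=O)c(CC=C(C)C)c(O)c1C=O | intermediate
9 | 4-[(tert-butyldimethylsilyl)oxy]benzaldehyde | CC(C)(C)[Si](C)(C)Oc1ccc(C=O)cc1 | starting material
10 | (E)-tert-butyldimethyl{4-[2-(4,4,5,5-tetramethyl-1,3,2-dioxaborolan-2-yl)ethenyl]phenoxy}silane | CC(C)(C)[Si](C)(C)Oc1ccc(/C=C/B2OC(C)(C)C(C)(C)O2)cc1 | intermediate
11 | (E)-2-{4-[(tert-butyldimethylsilyl)oxy]phenyl}ethenyl acetate | CC(=O)O/C=C/c1ccc(O[Si](C)(C)C(C)(C)C)cc1 | intermediate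
12 | 4-(dimethoxymethyl)-3-hydroxy-5-methoxy-2-(3-methylbut-2-en-1-yl)phenyl acetate | COc1cc(OC(C)=O)c(CC=C(C)C)c(O)c1C(OC)OC | intermediate
13 | (E)-5-methoxy-4-(methoxymethylidene)-2-(3-methylbut-2-en-1-yl)-3-oxocyclohexa-1,5-dien-1-yl acetate (reacting as its ion pair with the catalyst) | CO/C=C1/C(=O)C(CC=C(C)C)=C(OC(C)=O)C=C1OC | intermediate
14 | (2R,3S,4S)-2-{4-[(tert-butyldimethylsilyl)oxy]phenyl}-4,5-dimethoxy-8-(3-methylbut-2-en-1-yl)-3,4-dihydro-2H-chromene-3,7-diyl diacetate | COc1cc(OC(C)=O)c(CC=C(C)C)c2c1[C@H](OC)[C@H](OC(C)=O)[C@@H](c1ccc(O[Si](C)(C)C(C)(C)C)cc1)O2 | intermediate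
15 | (2R,3S,4S)-2-(4-hydroxyphenyl)-4,5-dimethoxy-8-(3-methylbut-2-en-1-yl)-3,4-dihydro-2H-chromene-3,7-diol | COc1cc(O)c(CC=C(C)C)c2c1[C@H](OC)[C@H](O)[C@@H](c1ccc(O)cc1)O2 | intermediate
16 | (2R,3S,4S)-2-(4-hydroxyphenyl)-5-methoxy-8-(3-methylbut-2-en-1-yl)-3,4-dihydro-2H-chromene-3,4,7-triol | COc1cc(O)c(CC=C(C)C)c2c1[C@H](O)[C@H](O)[C@@H](c1ccc(O)cc1)O2 | target

**Step count.** Total: 10 steps. Longest linear sequence: 8 steps (steps 1–5, 8, 9, 10).

**Steps most likely to fail**

Step 8. The C–C bond may form through the enol-ester mode (C2 instead of C3 attacking C4), the prenyl alkene may compete as nucleophile, or the catalyst may discriminate the alkene faces poorly. The fallback uses only known chemistry, sets out from 4 and comes back at 16. Compound 4 is lithiated as in step 3 (giving 5) and acylated with N-methoxy-N-methylacetamide to give 1-[6-methoxy-2,4-bis(methoxymethoxy)-3-(3-methylbut-2-en-1-yl)phenyl]ethan-1-one F1. Claisen–Schmidt condensation with commercial 4-(methoxymethoxy)benzaldehyde (KOH, EtOH) gives (E)-1-[6-methoxy-2,4-bis(methoxymethoxy)-3-(3-methylbut-2-en-1-yl)phenyl]-3-[4-(methoxymethoxy)phenyl]prop-2-en-1-one F2. Juliá–Colonna epoxidation (poly-L-leucine, urea–H2O2, DBU, THF), a nucleophilic peroxide addition that should leave the prenyl group alone, gives [6-methoxy-2,4-bis(methoxymethoxy)-3-(3-methylbut-2-en-1-yl)phenyl]{(2R,3S)-3-[4-(methoxymethoxy)phenyl]oxiran-2-yl}methanone F3. HCl in MeOH removes the MOM groups and the freed 2'-OH opens the epoxide at the benzylic carbon with inversion to give (2R,3R)-3,7-dihydroxy-2-(4-hydroxyphenyl)-5-methoxy-8-(3-methylbut-2-en-1-yl)-2,3-dihydro-4H-chromen-4-one F4. NaBH4 in EtOH is expected to give mainly (2R,3S,4R)-2-(4-hydroxyphenyl)-5-methoxy-8-(3-methylbut-2-en-1-yl)-3,4-dihydro-2H-chromene-3,4,7-triol F5, the 4α epimer, which is equilibrated in 1% aqueous AcOH as in step 10 to 16.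

Step 10. Stereoconvergence at C4 may be incomplete, and the C4 cation may condense with the nucleophilic ring A of a second molecule. The fallback sets out from 15 and comes back at 16. Compound 15 is ionised under the same mild acid in the presence of phenylboronic acid, so that only the cis-3,4-diol is drained from the equilibrating mixture as the cis-fused cyclic 3,4-O-phenylboronate of 16 F6. The boronate is then released under neutral conditions by transesterification with pinacol to give 16.

Step 7. Transmetalation of the pinacol boronate to divalent copper may be slow, with protodeboronation or homocoupling taking over. The fallback sets out from 10 and comes back at 11. Compound 10 is oxidised with NaBO3·4H2O in THF/H2O to 2-{4-[(tert-butyldimethylsilyl)oxy]phenyl}acetaldehyde F7, which is enol-acetylated (Ac2O, KOAc) to 11 together with its (Z)-isomer; the (E)-isomer is separated by chromatography.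

**Further compounds**

F1 | step 8 | 1-[6-methoxy-2,4-bis(methoxymethoxy)-3-(3-methylbut-2-en-1-yl)phenyl]ethan-1-one | COc1cc(OCOC)c(CC=C(C)C)c(OCOC)c1C(C)=O
F2 | step 8 | (E)-1-[6-methoxy-2,4-bis(methoxymethoxy)-3-(3-methylbut-2-en-1-yl)phenyl]-3-[4-(methoxymethoxy)phenyl]prop-2-en-1-one | COc1cc(OCOC)c(CC=C(C)C)c(OCOC)c1C(=O)/C=C/c1ccc(OCOC)cc1
F3 | step 8 | [6-methoxy-2,4-bis(methoxymethoxy)-3-(3-methylbut-2-en-1-yl)phenyl]{(2R,3S)-3-[4-(methoxymethoxy)phenyl]oxiran-2-yl}methanone | COc1cc(OCOC)c(CC=C(C)C)c(OCOC)c1C(=O)[C@@H]1O[C@H]1c1ccc(OCOC)cc1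
F4 | step 8 | (2R,3R)-3,7-dihydroxy-2-(4-hydroxyphenyl)-5-methoxy-8-(3-methylbut-2-en-1-yl)-2,3-dihydro-4H-chromen-4-one | COc1cc(O)c(CC=C(C)C)c2c1C(=O)[C@H](O)[C@@H](c1ccc(O)cc1)O2
F5 | step 8 | (2R,3S,4R)-2-(4-hydroxyphenyl)-5-methoxy-8-(3-methylbut-2-en-1-yl)-3,4-dihydro-2H-chromene-3,4,7-triol | COc1cc(O)c(CC=C(C)C)c2c1[C@@H](O)[C@H](O)[C@@H](c1ccc(O)cc1)O2
F6 | step 10 | cyclic 3,4-O-phenylboronate of 16 (2-phenyl-1,3,2-dioxaborolane cis-fused at C3–C4) | COc1cc(O)c(CC=C(C)C)c2c1[C@@H]1OB(c3ccccc3)O[C@@H]1[C@@H](c1ccc(O)cc1)O2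
F7 | step 7 | 2-{4-[(tert-butyldimethylsilyl)oxy]phenyl}acetaldehyde | CC(C)(C)[Si](C)(C)Oc1ccc(CC=O)cc1
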